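**Plan**

1. Locants used throughout: C1 ketone, C2 bridgehead CH, C3=C4(CH3), C5 quaternary bridgehead, C6 (lactone O–CH), C7, C8, C9, C10 (quaternary C–CH3), C11 (CH–CH3), C12 (lactone C=O); C1′H2–C2′H is the saturated two-carbon bridge and C2′ bears the 6-methylhepta-1,5-dien-2-yl chain.
2. Enabling feature: in the bicyclo[2.2.2]oct-5-en-2-one, the ring C1–C2–C3=C4–C5–C10 has its alkene flanked by both bridgeheads, so it is a [4+2] retron. Cutting C1–C2 and C5–C10 gives the diene C2=C3–C4=C5 (held in the ring C2–C3–C4–C5–C1′–C2′) and the dienophile C10(CH3)=C1, a ketene equivalent (nitroalkene; C1–NO2 to C1=O by Nef reaction).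
3. That diene ring with its chain is the skeleton of a prenyl-homologated (S)-carvone (carvone C=O carbon = C5, C(CH3) = C4, stereocenter = C2′), a chiral-pool match that spans the "monoterpene" half and C2–C5 of the sesquiterpenoid half.
4. Further cuts: C5–C6 (formylation of a dienyl triflate), C6–C7 (asymmetric alkenylation and lactonisation to a butenolide), C7–C8 and C11–CH3 (conjugate addition, enolate methylation), C10=C1 (Henry reaction, dehydration), chain C–C bonds (Claisen, Wittig).
5. Forward order of rings: carvone ring (given), then the lactone ring, then one-step closure of the cyclohexane (C5–C10) and of the bicyclo[2.2.2]octene by intramolecular Diels–Alder reaction, then Nef reaction.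
6. Stereochemistry: C2′ from (S)-carvone; C6 from the chiral chromium catalyst; C7 and C11 relayed from C6 (anti addition, anti alkylation); C2, C5 and C10 set in the cycloaddition by C2′ (face) and by C6 through allylic strain with the C4 methyl (tether orientation).

Key step: step 10

Remark: E and Z isomers of nitroalkene 19 and both C1 epimers of 20 converge on 22, so neither ratio matters; 20 is drawn as the endo-nitro epimer expected from (E)-19.

**Step 1**
Reactants: 1 (S)-(+)-carvone
Product: 2 (5S)-5-(3-hydroxyprop-1-en-2-yl)-2-methylcyclohex-2-en-1-one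
Conditions: SeO2 (cat.), t-BuOOH, CH2Cl2, 0 °C to rt
Reagents that add atoms: tert-butyl hydroperoxide CC(C)(C)OO
Why: Selenium dioxide allylic oxidation (ene reaction then [2,3]-shift) should occur at the methyl of the electron-rich isopropenyl alkene, the ring alkene being deactivated as an enone, and leaves the ring stereocenter untouched.

**Step 2**
Reactants: 2 (5S)-5-(3-hydroxyprop-1-en-2-yl)-2-methylcyclohex-2-en-1-one
Product: 4 4-[(1S)-4-methyl-5-oxocyclohex-3-en-1-yl]pent-4-enal, via allyl vinyl ether 3 (not isolated)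
Conditions: ethyl vinyl ether, Hg(OAc)2 (cat.), reflux; then xylene, 140 °C, sealed tube
Reagents that add atoms: ethyl vinyl ether C=COCC
Why: Mercury-catalysed transvinylation followed by Claisen rearrangement (chair-like [3,3] shift) should give the γ,δ-unsaturated aldehyde with the 1,1-disubstituted alkene regenerated next to the ring; no stereocenter is made.

**Step 3**
Reactants: 4 4-[(1S)-4-methyl-5-oxocyclohex-3-en-1-yl]pent-4-enal
Product: 5 (5S)-2-methyl-5-(6-methylhepta-1,5-dien-2-yl)cyclohex-2-en-1-one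
Conditions: i-PrPPh3I, n-BuLi, THF, 0 °C; then 4, −78 °C to 0 °C
Reagents that add atoms: isopropyltriphenylphosphonium iodide CC(C)[P+](c1ccccc1)(c1ccccc1)c1ccccc1.[I-]
Why: Wittig olefination with the non-stabilised isopropylidene ylide should be selective for the aldehyde over the hindered, conjugated ring ketone at low temperature.

**Step 4**
Reactants: 5 (5S)-2-methyl-5-(6-methylhepta-1,5-dien-2-yl)cyclohex-2-en-1-one
Product: 7 (5R)-2-methyl-5-(6-methylhepta-1,5-dien-2-yl)cyclohexa-1,3-dien-1-yl trifluoromethanesulfonate, via magnesium dienolate 6 (not isolated)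
Conditions: MeMgBr, FeCl3 (5 mol%), Et2O, −20 °C; then N-(5-chloropyridin-2-yl)bis(trifluoromethanesulfonimide), THF/DMPU, −20 °C to rt
Reagents that add atoms: N-(5-chloropyridin-2-yl)-1,1,1-trifluoro-N-[(trifluoromethyl)sulfonyl]methanesulfonamide FC(F)(F)S(=O)(=O)N(c1ccc(Cl)cn1)S(=O)(=O)C(F)(F)F
Why: Iron-catalysed Grignard deprotonation of the enone at its γ-CH2 should give the through-conjugated (linear) dienolate, and O-sulfonylation then fixes the diene in the position needed for the cycloaddition without touching the ring stereocenter.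

**Step 5**
Reactants: 7 (5R)-2-methyl-5-(6-methylhepta-1,5-dien-2-yl)cyclohexa-1,3-dien-1-yl trifluoromethanesulfonate
Product: 8 (5R)-2-methyl-5-(6-methylhepta-1,5-dien-2-yl)cyclohexa-1,3-diene-1-carbaldehyde
Conditions: Pd(OAc)2 (5 mol%), dppp, CO (1 atm), Et3SiH, Et3N, DMF, 60 °C
Reagents that add atoms: carbon monoxide [C-]#[O+]
Why: Palladium-catalysed reductive carbonylation (formylation) of the enol triflate, by oxidative addition, CO insertion and hydride transfer from the silane, should install C6 under conditions too weakly basic to disturb the ring stereocenter.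

**Step 6**
Reactants: 8 (5R)-2-methyl-5-(6-methylhepta-1,5-dien-2-yl)cyclohexa-1,3-diene-1-carbaldehyde; 9 ethyl (2Z)-3-iodoprop-2-enoate
Product: 12 (5S)-5-[(5R)-2-methyl-5-(6-methylhepta-1,5-dien-2-yl)cyclohexa-1,3-dien-1-yl]furan-2(5H)-one, via silyl ether 10 (not isolated), via hydroxy ester 11 (not isolated)
Conditions: CrCl2 (10 mol%), chiral N-[2-(4,5-dihydrooxazol-2-yl)aryl]sulfonamide ligand (11 mol%), Et3N (25 mol%), NiCl2·dmp (2 mol%; dmp = 2,9-dimethyl-1,10-phenanthroline), Mn, LiCl, Me3SiCl, MeCN, rt; then aq. citric acid, THF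
Reagents that add atoms: none
Why: In this catalytic asymmetric Nozaki–Hiyama–Kishi alkenylation the (Z)-alkenylchromium species adds 1,2 to the aldehyde inside the chiral chromium–sulfonamide complex, whose enantiomer is chosen to set C6 as S (reagent control, the remote ring stereocenter having little influence), and the (Z)-γ-hydroxy ester lactonises on mild acidic work-up.

**Step 7**
Reactants: 12 (5S)-5-[(5R)-2-methyl-5-(6-methylhepta-1,5-dien-2-yl)cyclohexa-1,3-dien-1-yl]furan-2(5H)-one; 13 2-(2-bromoethyl)-2-methyl-1,3-dioxolane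
Product: 16 (3S,4S,5S)-3-methyl-4-[2-(2-methyl-1,3-dioxolan-2-yl)ethyl]-5-[(5R)-2-methyl-5-(6-methylhepta-1,5-dien-2-yl)cyclohexa-1,3-dien-1-yl]oxolan-2-one, via Grignard reagent 14 (not isolated), via magnesium enolate 15 (not isolated)
Conditions: 13, Mg, THF; CuBr·SMe2 (10 mol%), THF, −78 °C, then 12; then MeI, DMPU, −78 °C to −20 °C
Reagents that add atoms: iodomethane CI
Why: Copper-catalysed conjugate addition to the butenolide should occur anti to the C6 dienyl group and the resulting enolate should be methylated anti to the new C7 chain (tandem 1,4-addition and alkylation), giving the all-trans 6S,7S,11S lactone.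

**Step 8**
Reactants: 16 (3S,4S,5S)-3-methyl-4-[2-(2-methyl-1,3-dioxolan-2-yl)ethyl]-5-[(5R)-2-methyl-5-(6-methylhepta-1,5-dien-2-yl)cyclohexa-1,3-dien-1-yl]oxolan-2-one
Product: 17 (3S,4S,5S)-3-methyl-4-(3-oxobutyl)-5-[(5R)-2-methyl-5-(6-methylhepta-1,5-dien-2-yl)cyclohexa-1,3-dien-1-yl]oxolan-2-one
Conditions: PPTS (cat.), acetone/H2O, 40 °C
Reagents that add atoms: water O
Why: Mild acid-catalysed ketal hydrolysis should free the methyl ketone without affecting the lactone or, at this acidity, the diene.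

**Step 9**
Reactants: 17 (3S,4S,5S)-3-methyl-4-(3-oxobutyl)-5-[(5R)-2-methyl-5-(6-methylhepta-1,5-dien-2-yl)cyclohexa-1,3-dien-1-yl]oxolan-2-one
Product: 18 (3S,4S,5S)-4-(3-hydroxy-3-methyl-4-nitrobutyl)-3-methyl-5-[(5R)-2-methyl-5-(6-methylhepta-1,5-dien-2-yl)cyclohexa-1,3-dien-1-yl]oxolan-2-one
Conditions: MeNO2 (solvent), DBU (20 mol%), 0 °C to rt
Reagents that add atoms: nitromethane C[N+](=O)[O-]
Why: Henry (nitroaldol) addition to the methyl ketone is driven by the excess of nitromethane, and the uncontrolled carbinol center is harmless because it is removed in step 10.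

**Step 10**
Reactants: 18 (3S,4S,5S)-4-(3-hydroxy-3-methyl-4-nitrobutyl)-3-methyl-5-[(5R)-2-methyl-5-(6-methylhepta-1,5-dien-2-yl)cyclohexa-1,3-dien-1-yl]oxolan-2-one
Product: 20 nitro cycloadduct (22 with CH–NO2 in place of the C1 carbonyl and the nitro group syn to the C3=C4 bridge), via nitroalkene 19 (not isolated)
Conditions: (CF3CO)2O, Et3N, CH2Cl2, −20 °C; cold aq. NaHCO3 wash, solvent exchange; PhMe (high dilution), BHT, 90 °C
Reagents that add atoms: none
Why: Trifluoroacetylation of the tertiary alcohol and E1cB loss of trifluoroacetate unmask nitroalkene 19, whose electron-poor C10=C1 bond then adds thermally, in a concerted and asynchronous normal-demand intramolecular Diels–Alder reaction, across C5 and C2 of the ring diene. The closest known reaction types are Diels–Alder reactions of nitroalkenes used as ketene equivalents and intramolecular Diels–Alder reactions of 1-tethered cyclohexa-1,3-dienes that give bicyclo[2.2.2]octenes. Two rings close: the cyclohexane C5–C6–C7–C8–C9–C10 through the C5–C10 bond (fused mode, four-atom tether from the diene terminus, chair-like) and the cyclohexene C1–C2–C3=C4–C5–C10, the [4+2] ring proper, which bridges the carvone-derived ring into the bicyclo[2.2.2]octene. C2 and C5 follow from the diene face attacked, which is the one anti to the C2′ side chain; C10 follows from the tether lying on the C1′H2 side so that the C10 methyl is endo (toward the new C3=C4 alkene), and C1 (nitro endo from the E isomer) is erased in step 11. Face and tether orientation are both dictated by C6: allylic 1,3-strain with the C4 methyl keeps H6 near the diene plane beside that methyl, which puts C7 on the face anti to the C2′ substituent (matched with it) and on the C1′ side, and turns the lactone oxygen to the other face. The step needs periselectivity for the all-carbon [4+2] (thermal conditions, no Lewis acid that would favour nitronate formation), a conjugated nitroalkene (no excess base, immediate use) and an intact diene (90 °C lies well below the onset of 1,5-hydrogen shifts), and the nitro group secures low-temperature reactivity of the trisubstituted dienophile.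

**Step 11**
Reactants: 20 nitro cycloadduct
Product: 22 CNP0385704.3, via potassium nitronate 21 (not isolated)
Conditions: KOt-Bu, THF, 0 °C; then aq. TiCl3, NH4OAc buffer, 0 °C to rt
Reagents that add atoms: water O
Why: In this Nef reaction in its reductive titanium trichloride form the nitronate is reduced to the imine and hydrolysed to the C1 ketone, and neither flanking carbon (bridgehead C2, quaternary C10) can epimerise.

**Compound list**

1 | (S)-(+)-carvone, (5S)-2-methyl-5-(prop-1-en-2-yl)cyclohex-2-en-1-one | C=C(C)[C@@H]1CC(=O)C(C)=CC1 | starting material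
2 | (5S)-5-(3-hydroxyprop-1-en-2-yl)-2-methylcyclohex-2-en-1-one | C=C(CO)[C@@H]1CC(=O)C(C)=CC1 | intermediate
3 | (5S)-5-[3-(ethenyloxy)prop-1-en-2-yl]-2-methylcyclohex-2-en-1-one | C=COCC(=C)[C@@H]1CC(=O)C(C)=CC1 | intermediate
4 | 4-[(1S)-4-methyl-5-oxocyclohex-3-en-1-yl]pent-4-enal | C=C(CCC=O)[C@@H]1CC(=O)C(C)=CC1 | intermediate
5 | (5S)-2-methyl-5-(6-methylhepta-1,5-dien-2-yl)cyclohex-2-en-1-one | C=C(CCC=C(C)C)[C@@H]1CC(=O)C(C)=CC1 | intermediate
6 | bromomagnesium (5R)-2-methyl-5-(6-methylhepta-1,5-dien-2-yl)cyclohexa-1,3-dien-1-olate | C=C(CCC=C(C)C)[C@@H]1CC(O[Mg]Br)=C(C)C=C1 | intermediate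
7 | (5R)-2-methyl-5-(6-methylhepta-1,5-dien-2-yl)cyclohexa-1,3-dien-1-yl trifluoromethanesulfonate | C=C(CCC=C(C)C)[C@@H]1CC(OS(=O)(=O)C(F)(F)F)=C(C)C=C1 | intermediate
8 | (5R)-2-methyl-5-(6-methylhepta-1,5-dien-2-yl)cyclohexa-1,3-diene-1-carbaldehyde | C=C(CCC=C(C)C)[C@@H]1CC(C=O)=C(C)C=C1 | intermediate
9 | ethyl (2Z)-3-iodoprop-2-enoate | CCOC(=O)/C=C\I | starting material
10 | ethyl (2Z,4S)-4-[(5R)-2-methyl-5-(6-methylhepta-1,5-dien-2-yl)cyclohexa-1,3-dien-1-yl]-4-[(trimethylsilyl)oxy]but-2-enoate | C=C(CCC=C(C)C)[C@@H]1CC(=C(C)C=C1)[C@@H](O[Si](C)(C)C)/C=C\C(=O)OCC | intermediate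
11 | ethyl (2Z,4S)-4-hydroxy-4-[(5R)-2-methyl-5-(6-methylhepta-1,5-dien-2-yl)cyclohexa-1,3-dien-1-yl]but-2-enoate | C=C(CCC=C(C)C)[C@@H]1CC(=C(C)C=C1)[C@@H](O)/C=C\C(=O)OCC | intermediate
12 | (5S)-5-[(5R)-2-methyl-5-(6-methylhepta-1,5-dien-2-yl)cyclohexa-1,3-dien-1-yl]furan-2(5H)-one | C=C(CCC=C(C)C)[C@@H]1CC(=C(C)C=C1)[C@H]2OC(=O)C=C2 | intermediate
13 | 2-(2-bromoethyl)-2-methyl-1,3-dioxolane | CC1(CCBr)OCCO1 | starting material
14 | [2-(2-methyl-1,3-dioxolan-2-yl)ethyl]magnesium bromide | CC1(CC[Mg]Br)OCCO1 | intermediate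
15 | bromomagnesium enolate of (4S,5S)-4-[2-(2-methyl-1,3-dioxolan-2-yl)ethyl]-5-[(5R)-2-methyl-5-(6-methylhepta-1,5-dien-2-yl)cyclohexa-1,3-dien-1-yl]oxolan-2-one | C=C(CCC=C(C)C)[C@@H]1CC(=C(C)C=C1)[C@H]2OC(O[Mg]Br)=C[C@@H]2CCC3(C)OCCO3 | intermediate
16 | (3S,4S,5S)-3-methyl-4-[2-(2-methyl-1,3-dioxolan-2-yl)ethyl]-5-[(5R)-2-methyl-5-(6-methylhepta-1,5-dien-2-yl)cyclohexa-1,3-dien-1-yl]oxolan-2-one | C=C(CCC=C(C)C)[C@@H]1CC(=C(C)C=C1)[C@H]2OC(=O)[C@@H](C)[C@@H]2CCC3(C)OCCO3 | intermediate
17 | (3S,4S,5S)-3-methyl-4-(3-oxobutyl)-5-[(5R)-2-methyl-5-(6-methylhepta-1,5-dien-2-yl)cyclohexa-1,3-dien-1-yl]oxolan-2-one | C=C(CCC=C(C)C)[C@@H]1CC(=C(C)C=C1)[C@H]2OC(=O)[C@@H](C)[C@@H]2CCC(C)=O | intermediate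
18 | (3S,4S,5S)-4-(3-hydroxy-3-methyl-4-nitrobutyl)-3-methyl-5-[(5R)-2-methyl-5-(6-methylhepta-1,5-dien-2-yl)cyclohexa-1,3-dien-1-yl]oxolan-2-one (both carbinol epimers) | C=C(CCC=C(C)C)[C@@H]1CC(=C(C)C=C1)[C@H]2OC(=O)[C@@H](C)[C@@H]2CCC(C)(O)C[N+](=O)[O-] | intermediate
19 | (3S,4S,5S)-3-methyl-4-[(3E)-3-methyl-4-nitrobut-3-en-1-yl]-5-[(5R)-2-methyl-5-(6-methylhepta-1,5-dien-2-yl)cyclohexa-1,3-dien-1-yl]oxolan-2-one | C=C(CCC=C(C)C)[C@@H]1CC(=C(C)C=C1)[C@H]2OC(=O)[C@@H](C)[C@@H]2CC/C(C)=C/[N+](=O)[O-] | intermediate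
20 | nitro cycloadduct: 22 with CH–NO2 in place of the C1 carbonyl, nitro syn to the C3=C4 bridge | C=C(CCC=C(C)C)[C@@H]1C[C@]23C(C)=C[C@H]1[C@@H]([N+](=O)[O-])[C@]2(C)CC[C@H]1[C@H](C)C(=O)O[C@@H]13 | intermediate
21 | potassium nitronate of 20 | C=C(CCC=C(C)C)[C@@H]1C[C@]23C(C)=C[C@H]1C(=[N+]([O-])[O-])[C@]2(C)CC[C@H]1[C@H](C)C(=O)O[C@@H]13.[K+] | intermediate
22 | CNP0385704.3: (2R,5S,6S,7S,10R,11S,2′R)-2′-(6-methylhepta-1,5-dien-2-yl)-1-oxo-2,5-ethanoeudesm-3-en-12,6-olide (locants as in the plan; C1′ on C5, C2′ on C2) | C=C(CCC=C(C)C)[C@@H]1C[C@]23C(C)=C[C@H]1C(=O)[C@]2(C)CC[C@H]1[C@H](C)C(=O)O[C@@H]13 | target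

Total step count: 11
Longest linear sequence: 11 steps, from (S)-carvone 1

**Steps most likely to fail**

Step 10. The nitroalkene may deconjugate to the allylic nitro isomer under the amine base, or the tertiary nitro alcohol may undergo retro-Henry cleavage during acylation. The tether may also fail to adopt the required orientation. The fallback sets out from ketone 17 and comes back at target 22. Ketone 17 is condensed with lithiated N-tert-butyl-2-(trimethylsilyl)ethanimine (Peterson-type formyl olefination, THF, −78 °C) to give the unsaturated N-tert-butyl imine F1. Aqueous oxalic acid hydrolyses this to the (E)-enal F2. Me2AlCl (CH2Cl2, −78 °C to −20 °C) then promotes the same intramolecular [4+2] by Lewis-acid activation of the enal at low temperature, giving the C1-formyl cycloadduct aldehyde F3. Copper-catalysed aerobic oxidative deformylation of this α-branched aldehyde (Cu(OAc)2, 2,2′-bipyridine, DABCO, O2, DMF) excises the formyl carbon and leaves the C1 ketone of 22. This replaces the nitro ketene equivalent by an enal and avoids both Henry chemistry and heating.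

Step 4. Deprotonation may take place at the α′-CH2 and give the cross-conjugated dienolate. The Grignard reagent may add 1,2 to the enone, or the dienolate may isomerise toward an aromatic ring. The fallback sets out from enone 5 and comes back at triflate 7. Equilibrating silylation (Me3SiCl, NaI, Et3N, MeCN, rt) relies on the thermodynamic preference for the through-conjugated isomer and gives the isolable silyl dienol ether F4, whose regiochemistry can be checked and purified. Methyllithium (THF, 0 °C) cleaves it to the lithium dienolate F5, which is O-sulfonylated with N-phenylbis(trifluoromethanesulfonimide) to give 7.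

Step 6. Asymmetric induction may be poor at the hindered, fully substituted dienal. The alkenylchromium species may isomerise from Z to E, which blocks lactonisation. The butenolide may epimerise by deprotonation at its doubly activated γ-position. The fallback sets out from dienal 8 and comes back at butenolide 12 through hydroxy ester 11. Addition of lithium ethyl propiolate (ethyl propiolate, LiHMDS, THF, −78 °C) gives the propargylic alcohol F6. MnO2 oxidises it to the ynone F7. Asymmetric transfer hydrogenation with RuCl(p-cymene)(TsDPEN) in i-PrOH, using the catalyst enantiomer that delivers the 4S alcohol, sets C6 by reagent-controlled ketone reduction and gives the (S)-propargylic alcohol F8. Semi-hydrogenation over Pd/CaCO3 poisoned with Pb(OAc)2 (quinoline, H2) gives 11, which lactonises to 12.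

**Further compounds**

F1 | step 10 | (3S,4S,5S)-4-[(3E)-5-(tert-butylimino)-3-methylpent-3-en-1-yl]-3-methyl-5-[(5R)-2-methyl-5-(6-methylhepta-1,5-dien-2-yl)cyclohexa-1,3-dien-1-yl]oxolan-2-one | C=C(CCC=C(C)C)[C@@H]1CC(=C(C)C=C1)[C@H]2OC(=O)[C@@H](C)[C@@H]2CC/C(C)=C/C=NC(C)(C)C
F2 | step 10 | (3S,4S,5S)-3-methyl-4-[(3E)-3-methyl-5-oxopent-3-en-1-yl]-5-[(5R)-2-methyl-5-(6-methylhepta-1,5-dien-2-yl)cyclohexa-1,3-dien-1-yl]oxolan-2-one | C=C(CCC=C(C)C)[C@@H]1CC(=C(C)C=C1)[C@H]2OC(=O)[C@@H](C)[C@@H]2CC/C(C)=C/C=O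
F3 | step 10 | C1-formyl cycloadduct: 22 with CH–CHO in place of the C1 carbonyl, formyl syn to the C3=C4 bridge | C=C(CCC=C(C)C)[C@@H]1C[C@]23C(C)=C[C@H]1[C@@H](C=O)[C@]2(C)CC[C@H]1[C@H](C)C(=O)O[C@@H]13
F4 | step 4 | trimethyl{[(5R)-2-methyl-5-(6-methylhepta-1,5-dien-2-yl)cyclohexa-1,3-dien-1-yl]oxy}silane | C=C(CCC=C(C)C)[C@@H]1CC(O[Si](C)(C)C)=C(C)C=C1
F5 | step 4 | lithium (5R)-2-methyl-5-(6-methylhepta-1,5-dien-2-yl)cyclohexa-1,3-dien-1-olate | C=C(CCC=C(C)C)[C@@H]1CC(O[Li])=C(C)C=C1
F6 | step 6 | ethyl 4-hydroxy-4-[(5R)-2-methyl-5-(6-methylhepta-1,5-dien-2-yl)cyclohexa-1,3-dien-1-yl]but-2-ynoate (both C4 epimers) | C=C(CCC=C(C)C)[C@@H]1CC(=C(C)C=C1)C(O)C#CC(=O)OCC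
F7 | step 6 | ethyl 4-[(5R)-2-methyl-5-(6-methylhepta-1,5-dien-2-yl)cyclohexa-1,3-dien-1-yl]-4-oxobut-2-ynoate | C=C(CCC=C(C)C)[C@@H]1CC(=C(C)C=C1)C(=O)C#CC(=O)OCC
F8 | step 6 | ethyl (4S)-4-hydroxy-4-[(5R)-2-methyl-5-(6-methylhepta-1,5-dien-2-yl)cyclohexa-1,3-dien-1-yl]but-2-ynoate | C=C(CCC=C(C)C)[C@@H]1CC(=C(C)C=C1)[C@@H](O)C#CC(=O)OCC
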